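The constants make the nucleophile hold acid 60.6 times as tightly as the free base does, so I keep the books on the nucleophile.

    electrophile + nucleophile → acid set free + product (k1 = 5.5 × 10⁻⁴ M⁻¹ s⁻¹)
    nucleophile + acid set free ⇌ protonated nucleophile, settled at all times (K2 = 40000 M⁻¹)
    acid set free + free base ⇌ salt of the base, settled at all times (K3 = 660 M⁻¹)
    nucleophile + protic impurity → quenched reagent (k4 = 0.012 M⁻¹ s⁻¹)
    crystals ⇌ product, rate k5*(cs5 - [product]) while solid is left; crystals form when [product] > cs5 (cs5 = 0.15 M, k5 = 7.5 × 10⁻⁴ s⁻¹)

| setting | green | grey | blue | teal |
|---|---|---|---|---|
| electrophile | 0.20 M (fed, over 15 h) | 0.20 M | 0.20 M | 0.20 M |
| nucleophile | 0.220 M | 0.220 M (fed, over 15 h) | 0.220 M | 0.220 M (in portions, 3, over 15 h) |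
| free base | 0.600 M | 0.600 M | 0.600 M | 0.600 M |
| protic impurity | 4.00 mM | 4.00 mM | 4.00 mM | 4.00 mM |
| time | 25 h | 25 h | 25 h | 25 h |
| remark | all else is in the flask from the start; the feed brings no volume worth counting | all else is in the flask from the start; the feed brings no volume worth counting | everything together at the start | first portion at the start, last at 15 h |

* the flask with the highest amount of product, in percent of the electrophile charged ("all alike" if they lie within 1.5 percentage points) (green / grey / blue / teal / all alike)
* final product, as a percentage of the electrophile charged, in green
* final product, as a percentage of the electrophile charged, in grey
* final product, as a percentage of the electrophile charged, in blue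
* final product, as a percentage of the electrophile charged, in teal

**Impurity entry.** In blue the protic impurity meets the nucleophile at full charge, so its half-life is 4.38 min, far shorter than the run. I book 1.82% of the nucleophile charge as quenched reagent, which leaves 98.2%.

**Acid entry.** Each product spends one nucleophile and sets free one acid. At the start of blue, the pull on the acid (constant times concentration) is 8800 for the nucleophile and 400 for the free base. So at the start of blue the acid lands on the nucleophile, and each product then costs two nucleophile. That cost is no cap, since the 0.600 M of free base is more than the 0.20 M of electrophile and can take up the acid. Counted one to one, the usable nucleophile of 0.216 M is more than the electrophile, so the electrophile is the limiting reagent.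

**The mark.** I call the mark the fraction of the electrophile charge that can become product while the nucleophile pays for both the reaction and the acid. The recipes share their charges, so they share this fraction: 54.0%, with 46.0% of the electrophile left. Past the mark, the base has to hold part of the acid. Counting every form of the nucleophile and the acid closes the books: the product fraction equals the mark plus (salt of the base + acid set free − free nucleophile), divided by twice the electrophile charge.

**Where I stop.** In blue the electrophile's lifetime against the full nucleophile charge is 2.30 h, much shorter than the 25 h run. I therefore expect blue to pass the mark, but the pace beyond it needs an integration I do not do by hand.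

**The forecast.** It names blue as the best flask, at 71.5% (range 69% to 74%), with green at 66.5%, grey at 66% and teal at 64.5%. Its grounds are that “the reaction stalls at roughly two-thirds to three-quarters conversion”. Its lowest figure is teal's. That figure stands above my mark.

**The result.** The flask with the most product is blue, at 71.6%, against 66.7% in green, 65.7% in grey and 64.5% in teal. After 25.0 h, blue holds 0.0776 M of salt of the base, and the mark plus that entry gives 71.6%. A neighbour like blue but charged with 0.50 M of electrophile has a mark of 21.6%. Its 0.152 M of salt brings the books to 36.7%, and its product after 25.0 h stands at 36.7%.

The constants used here were chosen freely, and the outcome is calculated.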